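**Retrosynthetic overview**
1. Target 5 is the Tishchenko homodimer of 3-(3,4-dimethoxyphenyl)propanal 4, which is the redox isomer of (E)-3,4-dimethoxycinnamyl alcohol 3 (2 × C11H14O3 = C22H28O6). One Ru–H-catalysed "isomerising Tishchenko" dimerisation of 3 therefore makes the ester C–O bond and both saturated C3 chains (new step).
2. Alcohol 3 comes from 1,2-reduction of ethyl (E)-3,4-dimethoxycinnamate 2.
3. Ester 2 comes from Wittig olefination of veratraldehyde 1.
4. No ring is formed (both arenes come from 1) and the target has no stereocentre.

Assumption: the target is achiral (no stereocentre, no stereogenic double bond), so "single enantiomer" needs no stereocontrol; the Wittig ylide is treated as a reagent that adds atoms, not as a numbered compound.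

**Step 1**
Reactants: 1 3,4-dimethoxybenzaldehyde (veratraldehyde)
Product: 2 ethyl (E)-3-(3,4-dimethoxyphenyl)prop-2-enoate
Conditions: Ph3P=CHCO2Et (1.1 equiv), PhMe, 90 °C, 12 h
Reagents that add atoms: ethyl (triphenylphosphoranylidene)acetate, CCOC(=O)C=P(c1ccccc1)(c1ccccc1)c1ccccc1
Why: Wittig olefination with a stabilised ylide gives the (E)-cinnamate (typically >95:5) driven by P=O formation; the aryl methyl ethers are inert and no stereocentre is formed.

**Step 2**
Reactants: 2 ethyl (E)-3-(3,4-dimethoxyphenyl)prop-2-enoate
Product: 3 (E)-3-(3,4-dimethoxyphenyl)prop-2-en-1-ol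
Conditions: DIBAL-H (2.5 equiv), CH2Cl2, −78 → 0 °C; aq. Rochelle salt
Reagents that add atoms: none
Why: DIBAL-H 1,2-reduction of an α,β-unsaturated ester at low temperature gives the allylic alcohol without touching the C=C (E geometry kept) or the aryl ethers.

**Step 3**
Reactants: 3 (E)-3-(3,4-dimethoxyphenyl)prop-2-en-1-ol (two molecules)
Product: 5 3-(3,4-dimethoxyphenyl)propyl 3-(3,4-dimethoxyphenyl)propanoate, via 3-(3,4-dimethoxyphenyl)propanal 4 (not isolated)
Conditions: RuH2(PPh3)4 (3 mol%), PhMe (1 M), 100 °C, sealed tube, Ar, 16 h
Reagents that add atoms: none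
Why: Proposed new method: a redox-neutral "isomerising Tishchenko" homodimerisation of a primary allylic alcohol with one Ru hydride catalyst, in which Ru–H first isomerises 3 to aldehyde 4 (Ru-alkoxide formation, β-hydride elimination and 1,4-hydride return on Ru, then tautomerisation), then inserts the C=O of 4 to give a Ru 3-arylpropoxide that adds to a second molecule of 4, and β-hydride elimination from the Ru hemiacetalate forms the ester and regenerates Ru–H; both stages are exergonic, the hydrogen inventory is closed in the sealed vessel so off-cycle unsaturated species are funnelled to the saturated ester, no base is present to trigger aldol chemistry, the reaction is 100% atom-economic and forms no stereocentre; the closest known reaction types are the Ru-hydride-catalysed redox isomerisation of allylic alcohols to saturated carbonyl compounds and the Ru-hydride-catalysed Tishchenko dimerisation of aldehydes (and dehydrogenative coupling of primary alcohols to esters), which to my knowledge have not been merged into one operation on a cinnamyl alcohol.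

**Compound list**
1 | 3,4-dimethoxybenzaldehyde (veratraldehyde) | COc1ccc(C=O)cc1OC | starting material
2 | ethyl (E)-3-(3,4-dimethoxyphenyl)prop-2-enoate | CCOC(=O)/C=C/c1ccc(OC)c(OC)c1 | intermediate
3 | (E)-3-(3,4-dimethoxyphenyl)prop-2-en-1-ol | OC/C=C/c1ccc(OC)c(OC)c1 | intermediate
4 | 3-(3,4-dimethoxyphenyl)propanal | O=CCCc1ccc(OC)c(OC)c1 | intermediate (not isolated)
5 | 3-(3,4-dimethoxyphenyl)propyl 3-(3,4-dimethoxyphenyl)propanoate (achiral) | COc1ccc(CCCOC(=O)CCc2ccc(OC)c(OC)c2)cc1OC | target

**Totals**
Total step count: 3. Longest linear sequence: 3.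

**Steps most likely to fail, with fallbacks**

Step 3 (proposed new step). The tandem may stall at aldehyde 4, lose catalyst through aldehyde decarbonylation, or give disproportionation mixtures. The fallback uses only known chemistry, sets out from compound 2 and comes back at compound 5. Compound 2 is hydrogenated (H2 1 atm, 10% Pd/C, EtOAc, rt) to ethyl 3-(3,4-dimethoxyphenyl)propanoate F1. One half of it is reduced with LiAlH4 (THF, 0 °C) to 3-(3,4-dimethoxyphenyl)propan-1-ol F2. The other half is saponified (LiOH, THF–H2O, rt, then HCl) to 3-(3,4-dimethoxyphenyl)propanoic acid F3. The alcohol and the acid are then joined by Steglich esterification (EDC·HCl, cat. DMAP, CH2Cl2, rt) to give 5.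

Step 1. The electron-rich aldehyde may react slowly, give an E/Z mixture, or leave Ph3P=O that is hard to remove. The fallback sets out from compound 1 and comes back at compound 2. Knoevenagel–Doebner condensation of 1 with malonic acid (pyridine, cat. piperidine, 100 °C) passes through 2-[(3,4-dimethoxyphenyl)methylidene]propanedioic acid F4, which is not isolated and decarboxylates in the flask to the crystalline (E)-3-(3,4-dimethoxyphenyl)prop-2-enoic acid F5. Fischer esterification (EtOH, cat. H2SO4, reflux) then gives 2.

Step 2. Risks are partial 1,4-reduction or over-reduction and losses in the aluminium work-up. The fallback avoids ester reduction altogether; it sets out from compound 1 and comes back at compound 3. Wittig two-carbon homologation of 1 with (triphenylphosphoranylidene)acetaldehyde (PhMe, 80 °C) gives (E)-3-(3,4-dimethoxyphenyl)prop-2-enal F6. Luche 1,2-reduction (NaBH4, CeCl3·7H2O, MeOH, 0 °C) then gives 3.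

**Further compounds**
F1 | step 3 | ethyl 3-(3,4-dimethoxyphenyl)propanoate | CCOC(=O)CCc1ccc(OC)c(OC)c1
F2 | step 3 | 3-(3,4-dimethoxyphenyl)propan-1-ol | OCCCc1ccc(OC)c(OC)c1
F3 | step 3 | 3-(3,4-dimethoxyphenyl)propanoic acid | OC(=O)CCc1ccc(OC)c(OC)c1
F4 | step 1 | 2-[(3,4-dimethoxyphenyl)methylidene]propanedioic acid | COc1ccc(C=C(C(=O)O)C(=O)O)cc1OC
F5 | step 1 | (E)-3-(3,4-dimethoxyphenyl)prop-2-enoic acid | COc1ccc(/C=C/C(=O)O)cc1OC
F6 | step 2 | (E)-3-(3,4-dimethoxyphenyl)prop-2-enal | COc1ccc(/C=C/C=O)cc1OC
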